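Ring B (the quinone) is cut at C5–C6 and C3–C4 together (numbering: C1=O, C2–OMe, C3–OMe, C4=O, C5 carries chroman C3, C6–H). This gives a silyl ynol ether (C5≡C4–OSi) and 3,4,5-trimethoxypyridazine, whose C6/C5/C4/C3 are ring B C6/C1/C2/C3 and whose N=N bridge leaves as N2. The ynol ether goes back to a chromane-3-carboxylate (carbonyl carbon = C4), and ring C is cut at O1–C2 and C3–C4 (salicylaldehyde plus acrolein).
Enabling feature: ring B has three contiguous oxygen-bearing carbons (C1, C2, C3) beside its only C–H carbon (C6), the pattern of a 3,4,5-trialkoxy-1,2-diazine. Its other two carbons are an oxygen-bearing carbon (C4) beside the fully substituted C5, the polarity pattern of an ynol ether.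
Forward order: ring A aldehyde (steps 1–3), ring C by oxa-Michael/aldol (step 4), C3 set (step 6), ynol ether by one-carbon homologation (step 7), benzenoid ring B by diazine cycloaddition with loss of N2 (step 9), quinone (step 10), release of the C8 phenol (step 11).
Stereochemistry: the single stereocenter, chroman C3, comes from the BINAP–ruthenium hydrogenation of step 6. The 1,2-shift of step 7 retains it, and no later step puts base or radical character at C3.
Key step: step 9

Assumption: (S)-BINAP is taken as the antipode that gives the (3R) acid; if the first run shows the opposite sense, the (R) ligand is used and nothing else changes.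

Step 1
Reactants: 1 2-hydroxy-3,4-dimethoxybenzaldehyde
Product: 2 2-(benzyloxy)-3,4-dimethoxybenzaldehyde
Conditions: BnBr, K2CO3, DMF, 60 °C
Reagents that add atoms: benzyl bromide, BrCc1ccccc1
Why: Williamson O-benzylation of the chelated ortho-hydroxyl masks the oxygen that becomes the C8 phenol of ring A as an ether that should survive the organolithium, silver, fluoride and oxidative steps and fall off by hydrogenolysis at the end.

Step 2
Reactants: 2 2-(benzyloxy)-3,4-dimethoxybenzaldehyde
Product: 4 2-(benzyloxy)-3,4-dimethoxyphenol, via aryl formate 3 (not isolated)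
Conditions: mCPBA, CH2Cl2, 0 °C to rt; then K2CO3, MeOH, rt
Reagents that add atoms: 3-chloroperoxybenzoic acid (mCPBA), OOC(=O)c1cccc(Cl)c1
Why: In this Dakin-type Baeyer–Villiger oxidation the electron-rich aryl group (ortho and para alkoxy) should migrate in the peracid adduct to give formate 3, whose methanolysis frees the phenol and so installs the fourth contiguous oxygen of ring A.

Step 3
Reactants: 4 2-(benzyloxy)-3,4-dimethoxyphenol
Product: 5 3-(benzyloxy)-2-hydroxy-4,5-dimethoxybenzaldehyde
Conditions: (CH2O)n, MgCl2, Et3N, MeCN, reflux; aq. HCl work-up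
Reagents that add atoms: paraformaldehyde (as formaldehyde), C=O
Why: The magnesium phenoxide-directed ortho-formylation (Casnati–Skattebøl) delivers formaldehyde only ortho to the free hydroxyl, and the single open ortho position of 4 is the future C4a, a second formaldehyde serving as hydride acceptor.

Step 4
Reactants: 5 3-(benzyloxy)-2-hydroxy-4,5-dimethoxybenzaldehyde; 6 acrolein
Product: 7 8-(benzyloxy)-6,7-dimethoxy-2H-chromene-3-carbaldehyde
Conditions: K2CO3, 1,4-dioxane, reflux
Reagents that add atoms: none
Why: Oxa-Michael addition of the phenoxide to acrolein followed by intramolecular aldol condensation onto the aryl aldehyde closes ring C as the 2H-chromene, the standard route from salicylaldehydes to 2H-chromene-3-carbaldehydes.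

Step 5
Reactants: 7 8-(benzyloxy)-6,7-dimethoxy-2H-chromene-3-carbaldehyde
Product: 8 8-(benzyloxy)-6,7-dimethoxy-2H-chromene-3-carboxylic acid
Conditions: NaClO2, NaH2PO4, 2-methylbut-2-ene, t-BuOH/H2O, rt
Reagents that add atoms: sodium chlorite, [Na+].[O-]Cl=O
Why: The Pinnick oxidation converts the conjugated aldehyde into the acid without touching the alkene or the benzyl ether, the alkene scavenger keeping hypochlorous acid away from the electron-rich ring A.

Step 6
Reactants: 8 8-(benzyloxy)-6,7-dimethoxy-2H-chromene-3-carboxylic acid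
Product: 10 methyl (3R)-8-(benzyloxy)-6,7-dimethoxychromane-3-carboxylate, via (3R)-carboxylic acid 9 (not isolated)
Conditions: H2 (50 atm), Ru(OAc)2[(S)-BINAP] (1 mol%), MeOH, 30 °C; vent; then Me3SiCHN2, MeOH/toluene, 0 °C
Reagents that add atoms: (trimethylsilyl)diazomethane, C[Si](C)(C)C=[N+]=[N-]
Why: Carboxylate-directed asymmetric hydrogenation of the trisubstituted 2-substituted acrylic acid with the BINAP–ruthenium dicarboxylate should set C3 by face-selective hydrogen delivery under control of the axially chiral ligand, and the base-free esterification avoids retro-oxa-Michael opening at the β-aryloxy stereocenter.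

Step 7
Reactants: 10 methyl (3R)-8-(benzyloxy)-6,7-dimethoxychromane-3-carboxylate
Product: 12 (3S)-8-(benzyloxy)-6,7-dimethoxy-3-({[tri(propan-2-yl)silyl]oxy}ethynyl)chromane, via lithium ynolate 11 (not isolated)
Conditions: CH2Br2, lithium 2,2,6,6-tetramethylpiperidide, THF, −78 °C; LiN(SiMe3)2; n-BuLi, −78 °C to rt; then i-Pr3SiCl, −78 to 0 °C
Reagents that add atoms: dibromomethane, BrCBr; chlorotri(propan-2-yl)silane, CC(C)[Si](Cl)(C(C)C)C(C)C
Why: In the Kowalski ester homologation dibromomethyllithium adds to the ester, the bromo carbenoid enolate rearranges by 1,2-shift of the chromanyl group with retention at C3 to ynolate 11, and the bulky silyl chloride should trap it on oxygen (the descriptor changes from R to S only because the priorities change).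

Step 8
Reactants: 13 3,4,5-trichloropyridazine
Product: 14 3,4,5-trimethoxypyridazine
Conditions: NaOMe (5 equiv), MeOH, reflux (sealed tube at 100 °C if the last chloride is slow)
Reagents that add atoms: sodium methoxide, [Na+].[O-]C
Why: Three successive nucleophilic aromatic substitutions by methoxide at carbons activated by the ring nitrogens (C3 alpha, C4 and C5 gamma) replace all three chlorides, so no regiochemical question arises.

Step 9
Reactants: 12 (3S)-8-(benzyloxy)-6,7-dimethoxy-3-({[tri(propan-2-yl)silyl]oxy}ethynyl)chromane; 14 3,4,5-trimethoxypyridazine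
Product: 16 (3S)-8-(benzyloxy)-6,7-dimethoxy-3-(3,4,5-trimethoxy-2-{[tri(propan-2-yl)silyl]oxy}phenyl)chromane, via diazabicyclooctatriene 15 (not isolated)
Conditions: AgN(SO2CF3)2 (10 mol%), 2,2'-bipyridine (10 mol%), 14 (3 equiv), 4 Å molecular sieves, ClCH2CH2Cl, 60 °C
Reagents that add atoms: none
Why: Proposed new method: silver bound to N1 of 14 lowers the LUMO of the C6=N1 azomethine unit, the nucleophilic ynol ether carbon that carries the chromanyl group attacks the C6–H carbon, and the hydrazonide carbon C3 of the resulting 1,6-dihydropyridazinide closes onto the silyl ketenium carbon to give 2,3-diazabicyclo[2.2.2]octatriene 15, which loses N2 by retro-[4+2] and aromatizes. The closest known reaction type is the silver-catalysed formal inverse-electron-demand Diels–Alder reaction of phthalazines with siloxy alkynes to siloxynaphthalenes; the extension is to a monocyclic, electron-rich trialkoxypyridazine, which is why heat and a higher catalyst loading are planned. The one new ring, the carbocycle that becomes ring B, is closed in a formal [4+2] mode (four carbons C6–C5–C4–C3 of the diazine, two of the alkyne), the second bond by 6-exo-dig attack on the ketenium carbon. No stereocenter is formed in 16 (the bridgeheads of 15 vanish with N2), and chroman C3 keeps its configuration because nothing in the neutral medium can remove its hydrogen. The step needs regiocontrol, secured by the polarized O–C≡C unit and by the difference between the open C6–H azomethine carbon and the methoxy-blocked imidate carbon C3 of 14, and chemoselectivity for the diazine over dimerization or hydration of the ynol ether, secured by dry conditions and excess 14.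

Step 10
Reactants: 16 (3S)-8-(benzyloxy)-6,7-dimethoxy-3-(3,4,5-trimethoxy-2-{[tri(propan-2-yl)silyl]oxy}phenyl)chromane
Product: 18 5-[(3S)-8-(benzyloxy)-6,7-dimethoxychroman-3-yl]-2,3-dimethoxycyclohexa-2,5-diene-1,4-dione, via trimethoxyphenol 17 (not isolated)
Conditions: Bu4NF, AcOH, MeCN, 0 °C to rt; then H2O, PhI(OAc)2, 0 °C
Reagents that add atoms: water, O
Why: Fluoride cleaves the aryl silyl ether and the hypervalent iodine reagent then oxidizes the para-methoxyphenol, water adding para to the hydroxyl and methanol leaving from the hemiketal (oxidative demethylation to the para-quinone), while the fully etherified ring A should not react under these conditions.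

Step 11
Reactants: 18 5-[(3S)-8-(benzyloxy)-6,7-dimethoxychroman-3-yl]-2,3-dimethoxycyclohexa-2,5-diene-1,4-dione
Product: 20 5-[(3S)-8-hydroxy-6,7-dimethoxychroman-3-yl]-2,3-dimethoxycyclohexa-2,5-diene-1,4-dione (target CNP0269725.1), via hydroquinone 19 (not isolated)
Conditions: H2 (1 atm), 10% Pd on carbon, EtOAc, rt; filter under N2; then Ag2O, rt
Reagents that add atoms: none
Why: Hydrogenolysis removes the benzyl ether while the quinone rests as hydroquinone 19, and Ag2O should reoxidize this electron-rich hydroquinone much faster than the ring A phenol, so the quinone returns with C3 and the free C8 hydroxyl untouched.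

Compound list
1 | 2-hydroxy-3,4-dimethoxybenzaldehyde | COc1ccc(C=O)c(O)c1OC | starting material
2 | 2-(benzyloxy)-3,4-dimethoxybenzaldehyde | COc1ccc(C=O)c(OCc2ccccc2)c1OC | intermediate
3 | 2-(benzyloxy)-3,4-dimethoxyphenyl formate | COc1ccc(OC=O)c(OCc2ccccc2)c1OC | intermediate (not isolated)
4 | 2-(benzyloxy)-3,4-dimethoxyphenol | COc1ccc(O)c(OCc2ccccc2)c1OC | intermediate
5 | 3-(benzyloxy)-2-hydroxy-4,5-dimethoxybenzaldehyde | COc1cc(C=O)c(O)c(OCc2ccccc2)c1OC | intermediate
6 | acrolein (prop-2-enal) | C=CC=O | starting material
7 | 8-(benzyloxy)-6,7-dimethoxy-2H-chromene-3-carbaldehyde | COc1cc2C=C(C=O)COc2c(OCc3ccccc3)c1OC | intermediate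
8 | 8-(benzyloxy)-6,7-dimethoxy-2H-chromene-3-carboxylic acid | COc1cc2C=C(C(O)=O)COc2c(OCc3ccccc3)c1OC | intermediate
9 | (3R)-8-(benzyloxy)-6,7-dimethoxychromane-3-carboxylic acid | OC(=O)[C@H]1COc2c(OCc3ccccc3)c(OC)c(OC)cc2C1 | intermediate (not isolated)
10 | methyl (3R)-8-(benzyloxy)-6,7-dimethoxychromane-3-carboxylate | COC(=O)[C@H]1COc2c(OCc3ccccc3)c(OC)c(OC)cc2C1 | intermediate
11 | lithium 2-[(3S)-8-(benzyloxy)-6,7-dimethoxychroman-3-yl]ethynolate | [Li+].[O-]C#C[C@H]1COc2c(OCc3ccccc3)c(OC)c(OC)cc2C1 | intermediate (not isolated)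
12 | (3S)-8-(benzyloxy)-6,7-dimethoxy-3-({[tri(propan-2-yl)silyl]oxy}ethynyl)chromane | CC(C)[Si](OC#C[C@H]1COc2c(OCc3ccccc3)c(OC)c(OC)cc2C1)(C(C)C)C(C)C | intermediate
13 | 3,4,5-trichloropyridazine | Clc1cnnc(Cl)c1Cl | starting material
14 | 3,4,5-trimethoxypyridazine | COc1cnnc(OC)c1OC | intermediate
15 | 5-[(3S)-8-(benzyloxy)-6,7-dimethoxychroman-3-yl]-1,7,8-trimethoxy-6-{[tri(propan-2-yl)silyl]oxy}-2,3-diazabicyclo[2.2.2]octa-2,5,7-triene (both bridgehead configurations) | COC1=C(OC)C2(OC)N=NC1C(=C2O[Si](C(C)C)(C(C)C)C(C)C)[C@H]1COc3c(OCc4ccccc4)c(OC)c(OC)cc3C1 | intermediate (not isolated)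
16 | (3S)-8-(benzyloxy)-6,7-dimethoxy-3-(3,4,5-trimethoxy-2-{[tri(propan-2-yl)silyl]oxy}phenyl)chromane | COc1cc([C@H]2COc3c(OCc4ccccc4)c(OC)c(OC)cc3C2)c(O[Si](C(C)C)(C(C)C)C(C)C)c(OC)c1OC | intermediate
17 | 6-[(3S)-8-(benzyloxy)-6,7-dimethoxychroman-3-yl]-2,3,4-trimethoxyphenol | COc1cc([C@H]2COc3c(OCc4ccccc4)c(OC)c(OC)cc3C2)c(O)c(OC)c1OC | intermediate (not isolated)
18 | 5-[(3S)-8-(benzyloxy)-6,7-dimethoxychroman-3-yl]-2,3-dimethoxycyclohexa-2,5-diene-1,4-dione | COC1=C(OC)C(=O)C([C@H]2COc3c(OCc4ccccc4)c(OC)c(OC)cc3C2)=CC1=O | intermediate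
19 | 5-[(3S)-8-hydroxy-6,7-dimethoxychroman-3-yl]-2,3-dimethoxybenzene-1,4-diol | COc1c(O)cc([C@H]2COc3c(O)c(OC)c(OC)cc3C2)c(O)c1OC | intermediate (not isolated)
20 | 5-[(3S)-8-hydroxy-6,7-dimethoxychroman-3-yl]-2,3-dimethoxycyclohexa-2,5-diene-1,4-dione | COC1=C(OC)C(=O)C([C@H]2COc3c(cc(OC)c(OC)c3O)C2)=CC1=O | target

Total step count: 11. Longest linear sequence: 10 (steps 1–7 and 9–11; step 8 is the side branch).

Steps most likely to fail

Step 9 (the step under the label). The process at risk is non-engagement: the three methoxy groups raise the LUMO of the diazine so that the first C–C bond does not form, and the ynol ether is consumed instead by silver-promoted dimerization, hydration, or attack of a ring nitrogen on the ketenium carbon. The fallback uses known chemistry, a Moore cyclization on a squarate, and runs from ester 10 back to quinone 18. Ester 10 is reduced with i-Bu2AlH (CH2Cl2, −78 °C) to (3R)-8-(benzyloxy)-6,7-dimethoxychromane-3-carbaldehyde F1. Without contact with base, F1 is taken into the Corey–Fuchs olefination (CBr4, PPh3, CH2Cl2, 0 °C) to give (3S)-8-(benzyloxy)-3-(2,2-dibromoethenyl)-6,7-dimethoxychromane F2. n-BuLi (2 equiv, THF, −78 °C) converts F2 into lithium [(3S)-8-(benzyloxy)-6,7-dimethoxychroman-3-yl]ethynide F3, which adds to one carbonyl group of dimethyl squarate (COC1=C(OC)C(=O)C1=O) to give 4-{[(3S)-8-(benzyloxy)-6,7-dimethoxychroman-3-yl]ethynyl}-4-hydroxy-2,3-dimethoxycyclobut-2-en-1-one F4. Heating F4 in p-xylene (138 °C) should open the four-membered ring to the alkynyl vinylketene, which closes and transfers hydrogen to give quinone 18, from where step 11 follows. Steps 7 to 10 are then not needed.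

Step 7. The process at risk is loss of configuration: if a lithium amide enolizes ester 10 before the dibromomethyl anion adds, the ring C aryloxide can leave by β-elimination and add back, scrambling C3. Silylation of ynolate 11 on carbon instead of oxygen is a second risk. The fallback runs from ester 10 back to ynol ether 12 and has no amide base present at the addition stage. Bromomethyllithium, made in the flask from CH2Br2 and n-BuLi (THF, −90 °C) in the presence of 10, should give 2-bromo-1-[(3R)-8-(benzyloxy)-6,7-dimethoxychroman-3-yl]ethan-1-one F5. LiN(SiMe3)2 (−78 °C) then removes a proton from the CH2Br group, t-BuLi exchanges bromine for lithium, the keto dianion rearranges on warming to ynolate 11, and i-Pr3SiCl gives 12.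

Step 6. The process at risk is poor or reversed facial selectivity in the hydrogen transfer to the cyclic trisubstituted acrylic acid. The fallback replaces catalyst control by resolution and runs from acid 8 back to acid 9. Hydrogenation of 8 with the achiral catalyst [Rh(nbd)(dppb)]BF4 (H2, Et3N, MeOH), which leaves the benzyl ether alone, gives racemic 8-(benzyloxy)-6,7-dimethoxychromane-3-carboxylic acid F6. Crystallization with 1-phenylethylamine (the enantiomer that makes the salt of the (3R) acid the less soluble one) gives 1-phenylethan-1-aminium (3R)-8-(benzyloxy)-6,7-dimethoxychromane-3-carboxylate F7. Aqueous HCl then frees acid 9, which is esterified as in the second part of step 6.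

Further compounds
F1 | step 9 | (3R)-8-(benzyloxy)-6,7-dimethoxychromane-3-carbaldehyde | O=C[C@H]1COc2c(OCc3ccccc3)c(OC)c(OC)cc2C1
F2 | step 9 | (3S)-8-(benzyloxy)-3-(2,2-dibromoethenyl)-6,7-dimethoxychromane | BrC(Br)=C[C@H]1COc2c(OCc3ccccc3)c(OC)c(OC)cc2C1
F3 | step 9 | lithium [(3S)-8-(benzyloxy)-6,7-dimethoxychroman-3-yl]ethynide | [Li+].[C-]#C[C@H]1COc2c(OCc3ccccc3)c(OC)c(OC)cc2C1
F4 | step 9 | 4-{[(3S)-8-(benzyloxy)-6,7-dimethoxychroman-3-yl]ethynyl}-4-hydroxy-2,3-dimethoxycyclobut-2-en-1-one | COC1=C(OC)C(O)(C#C[C@H]2COc3c(OCc4ccccc4)c(OC)c(OC)cc3C2)C1=O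
F5 | step 7 | 2-bromo-1-[(3R)-8-(benzyloxy)-6,7-dimethoxychroman-3-yl]ethan-1-one | BrCC(=O)[C@H]1COc2c(OCc3ccccc3)c(OC)c(OC)cc2C1
F6 | step 6 | racemic 8-(benzyloxy)-6,7-dimethoxychromane-3-carboxylic acid | OC(=O)C1COc2c(OCc3ccccc3)c(OC)c(OC)cc2C1
F7 | step 6 | 1-phenylethan-1-aminium (3R)-8-(benzyloxy)-6,7-dimethoxychromane-3-carboxylate (the amine, a single enantiomer, is drawn without its configuration) | CC([NH3+])c1ccccc1.[O-]C(=O)[C@H]1COc2c(OCc3ccccc3)c(OC)c(OC)cc2C1
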